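**Strategy.** Ring A, the cyclohexenone (C1 carbonyl, C2=C3, C4–C6), is cut at C1–C2 and C3–C4 into an internal alkyne (C2≡C3) and a four-membered ketone (C1, C6, C5, C4). In the key step zerovalent nickel inserts the alkyne into the C1–C4 bond of (S)-2-(silyloxymethyl)cyclobutanone. One operation joins the two advanced fragments, enlarges the four-membered ring by two carbons and creates the tetrasubstituted enone with all three stereocentres already in place. It exploits the steric contrast at C2=C3 (sec-alkyl side chain against the quaternary carbon of ring B) and at C1 (free C4 methylene against substituted C6). The precursors are a Roche-ester-derived alkyne and a cyclobutanone that is itself made by cyclopropane enlargement.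

Key step: step 9

Numbering used: ring A = cyclohexenone, C1 (C=O), C2 (side chain), C3 (bears ring B), C4, C5, C6 (bears CH2O). Ring B = 1,3,3-trimethylcyclohexyl.
Assumption: in step 4 the ligand enantiomer used is the one that adds methyl to the enone face giving the (S)-quaternary carbon; both enantiomers of the leucinol-derived salt are accessible.
Assumption: ethyl 2-cyclopropylideneacetate is treated as a catalogue compound.

Step 1
Reactants: 1 methyl (S)-3-hydroxy-2-methylpropanoate
Product: 2 methyl (S)-3-(benzyloxy)-2-methylpropanoate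
Conditions: BnOC(=NH)CCl3, TfOH (cat.), CH2Cl2/cyclohexane, 0 °C to rt
Reagents that add atoms: benzyl 2,2,2-trichloroacetimidate, N=C(OCc1ccccc1)C(Cl)(Cl)Cl
Why: Acid-catalysed trichloroacetimidate O-benzylation works without base, so the α-stereocentre of the β-hydroxy ester (the later side-chain centre) is neither epimerised nor lost by elimination.

Step 2
Reactants: 2 methyl (S)-3-(benzyloxy)-2-methylpropanoate
Product: 4 (R)-{[(2-methylbut-3-yn-1-yl)oxy]methyl}benzene, via aldehyde 3 (not isolated)
Conditions: iBu2AlH, CH2Cl2, −78 °C; then MeOH, K2CO3, MeC(O)C(N2)P(O)(OMe)2, −78 °C to rt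
Reagents that add atoms: dimethyl (1-diazo-2-oxopropyl)phosphonate, CC(=O)C(=[N+]=[N-])P(=O)(OC)OC
Why: Partial ester reduction followed in the same flask by Ohira–Bestmann (Seyferth–Gilbert) homologation turns the ester carbon into a terminal alkyne without isolating the epimerisable aldehyde, and the stereocentre is carried over unchanged (the descriptor changes only through priorities).

Step 3
Reactants: 4 (R)-{[(2-methylbut-3-yn-1-yl)oxy]methyl}benzene; 5 3-ethoxycyclohex-2-en-1-one
Product: 7 3-[(3R)-4-(benzyloxy)-3-methylbut-1-yn-1-yl]cyclohex-2-en-1-one, via tertiary propargylic alcohol 6 (not isolated)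
Conditions: n-BuLi, THF, −78 °C; 5, −78 to 0 °C; then 1 M aq HCl, rt
Reagents that add atoms: water, O
Why: Stork–Danheiser transposition, in which 1,2-addition of the lithium acetylide to the vinylogous ester and acidic hydrolysis with loss of ethanol give the 3-alkynyl enone, and no stereocentre is touched.

Step 4
Reactants: 7 3-[(3R)-4-(benzyloxy)-3-methylbut-1-yn-1-yl]cyclohex-2-en-1-one
Product: 8 (3S)-3-[(3R)-4-(benzyloxy)-3-methylbut-1-yn-1-yl]-3-methylcyclohexan-1-one
Conditions: MeMgBr, Cu(OTf)2 (6 mol %), leucinol-derived N-mesityl-N'-(1-hydroxy-4-methylpentan-2-yl)imidazolinium hexafluorophosphate (9 mol %), Et2O, −30 to 0 °C; then 1 M aq HCl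
Reagents that add atoms: methylmagnesium bromide, C[Mg]Br
Why: Copper-catalysed asymmetric conjugate addition of a Grignard reagent to a cyclic enynone, where the hydroxyalkyl NHC–copper catalyst favours 1,4- over 1,6-addition and its chiral pocket, not the remote side-chain centre, selects the enone face and sets the quaternary carbon as (S).

Step 5
Reactants: 8 (3S)-3-[(3R)-4-(benzyloxy)-3-methylbut-1-yn-1-yl]-3-methylcyclohexan-1-one
Product: 9 ({(2R)-2-methyl-4-[(1S)-1,3,3-trimethylcyclohexyl]but-3-yn-1-yl}oxymethyl)benzene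
Conditions: Me2Zn, TiCl4 (gives Me2TiCl2), CH2Cl2, −30 °C to rt
Reagents that add atoms: dimethylzinc, C[Zn]C
Why: Reetz geminal dimethylation, in which methyl addition, ionisation of the tertiary titanium alkoxide and a second methyl transfer convert C=O directly into CMe2, while the slim axial-tolerant alkynyl group keeps the 1,3-strain low and the existing centres are not involved.

Step 6
Reactants: 10 ethyl 2-cyclopropylideneacetate
Product: 11 2-cyclopropylideneethan-1-ol
Conditions: iBu2AlH (2.2 equiv), CH2Cl2, −78 to 0 °C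
Reagents that add atoms: none
Why: 1,2-Reduction of an α,β-unsaturated ester with iBu2AlH gives the allylic alcohol and leaves the strained exocyclic alkene untouched.

Step 7
Reactants: 11 2-cyclopropylideneethan-1-ol
Product: 13 (2S)-2-(hydroxymethyl)cyclobutan-1-one, via oxaspiropentane 12 (not isolated)
Conditions: Ti(OiPr)4 (10 mol %), D-(−)-diisopropyl tartrate (12 mol %), t-BuOOH (decane), 4 Å MS, CH2Cl2, −20 °C, then rt
Reagents that add atoms: tert-butyl hydroperoxide, CC(C)(C)OO
Why: Sharpless asymmetric epoxidation with the D-(−)-tartrate should give the (R)-oxaspiropentane, which opens under the titanium Lewis acid while a cyclopropane C–C bond migrates anti to the breaking C–O bond (oxaspiropentane-to-cyclobutanone semipinacol rearrangement), so inversion at the carbinyl carbon sets the (S)-centre that becomes C6.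

Step 8
Reactants: 13 (2S)-2-(hydroxymethyl)cyclobutan-1-one
Product: 14 (2S)-2-{[(tert-butyldimethylsilyl)oxy]methyl}cyclobutan-1-one
Conditions: TBSCl, imidazole, CH2Cl2, 0 °C
Reagents that add atoms: tert-butyldimethylsilyl chloride, CC(C)(C)[Si](C)(C)Cl
Why: Standard silylation of a primary alcohol, in which the α-centre should hold because enolisation of a cyclobutanone is disfavoured by ring strain and imidazole is a weak base.

Step 9
Reactants: 9 ({(2R)-2-methyl-4-[(1S)-1,3,3-trimethylcyclohexyl]but-3-yn-1-yl}oxymethyl)benzene; 14 (2S)-2-{[(tert-butyldimethylsilyl)oxy]methyl}cyclobutan-1-one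
Product: 15 (6S)-2-[(2R)-1-(benzyloxy)propan-2-yl]-6-{[(tert-butyldimethylsilyl)oxy]methyl}-3-[(1S)-1,3,3-trimethylcyclohexyl]cyclohex-2-en-1-one
Conditions: Ni(cod)2 (10–20 mol %), PCy3 (20–40 mol %), toluene, 100 °C, sealed tube, Ar
Reagents that add atoms: none
Why: Ni(cod)2/PCy3 binds the alkyne and the strained C=O of 14 and couples them oxidatively to a spiro oxanickelacyclopentene (new C1–C2 bond), strain-driven β-carbon elimination then cleaves the cyclobutane C1–C4 bond to a seven-membered nickelacycle, and C(sp2)–C(sp3) reductive elimination forms C3–C4 and returns zerovalent nickel. The closest known reaction type is the nickel-catalysed intermolecular insertion of internal alkynes into cyclobutanones (formal [4+2], two-carbon ring expansion), which has also been shown on enantiopure 2-substituted four-membered amino ketones. Ring A is closed by reductive elimination from the seven-membered metallacycle, that is by four-to-six ring enlargement and not by cyclisation of an open chain. No new stereocentre is formed: C6, the side-chain carbon and the ring B quaternary carbon are spectators, because no bond at these atoms is broken and the medium is neutral and aprotic. Two selectivities are needed: the alkyne orientation is secured because the tert-alkyl (ring B) end stays next to nickel and away from the forming C1–C2 bond so that the sec-alkyl end bonds to C1, and the cleavage site is secured because β-carbon elimination towards the unsubstituted C4 methylene gives a primary alkylnickel and avoids the substituted C6. The doubly branched alkyne cannot oligomerise, which allows slow turnover at high temperature.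

Step 10
Reactants: 15 (6S)-2-[(2R)-1-(benzyloxy)propan-2-yl]-6-{[(tert-butyldimethylsilyl)oxy]methyl}-3-[(1S)-1,3,3-trimethylcyclohexyl]cyclohex-2-en-1-one
Product: 16 (6S)-6-{[(tert-butyldimethylsilyl)oxy]methyl}-2-[(2R)-1-hydroxypropan-2-yl]-3-[(1S)-1,3,3-trimethylcyclohexyl]cyclohex-2-en-1-one
Conditions: H2 (1 atm), Pd/C, EtOAc, rt
Reagents that add atoms: none
Why: Hydrogenolysis of the benzyl ether under neutral conditions should spare the silyl ether and the shielded tetrasubstituted enone and leave the α-keto centre C6 untouched.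

Step 11
Reactants: 16 (6S)-6-{[(tert-butyldimethylsilyl)oxy]methyl}-2-[(2R)-1-hydroxypropan-2-yl]-3-[(1S)-1,3,3-trimethylcyclohexyl]cyclohex-2-en-1-one
Product: 18 (2R)-2-{(5S)-5-{[(tert-butyldimethylsilyl)oxy]methyl}-6-oxo-2-[(1S)-1,3,3-trimethylcyclohexyl]cyclohex-1-en-1-yl}propanoic acid, via aldehyde 17 (not isolated)
Conditions: TEMPO (cat.), NaClO2, NaOCl (cat.), MeCN/pH 6.7 phosphate buffer, 35 °C
Reagents that add atoms: sodium chlorite, [Na+].[O-]Cl=O
Why: TEMPO/chlorite oxidation (Anelli oxidation coupled to a Pinnick step in one flask) consumes the α-chiral aldehyde as fast as it forms at near-neutral pH, which protects both the side-chain centre and C6 from epimerisation and the β-silyloxy ketone from elimination.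

Step 12
Reactants: 18 (2R)-2-{(5S)-5-{[(tert-butyldimethylsilyl)oxy]methyl}-6-oxo-2-[(1S)-1,3,3-trimethylcyclohexyl]cyclohex-1-en-1-yl}propanoic acid
Product: 20 (2R)-2-{(5S)-5-[(formyloxy)methyl]-6-oxo-2-[(1S)-1,3,3-trimethylcyclohexyl]cyclohex-1-en-1-yl}propanoic acid, via hydroxy acid 19 (not isolated)
Conditions: HCO2H (98 %, neat), rt
Reagents that add atoms: formic acid, O=CO
Why: Acidolysis of the primary silyl ether and Fischer-type formylation of the freed alcohol take place in the same medium, base is avoided so that β-elimination and epimerisation at C6 are suppressed, and the free carboxylic acid is unaffected.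

**Compound list**
1 | methyl (S)-3-hydroxy-2-methylpropanoate | C[C@@H](CO)C(=O)OC | starting material
2 | methyl (S)-3-(benzyloxy)-2-methylpropanoate | C[C@@H](COCc1ccccc1)C(=O)OC | intermediate
3 | (S)-3-(benzyloxy)-2-methylpropanal | C[C@@H](COCc1ccccc1)C=O | intermediate
4 | (R)-{[(2-methylbut-3-yn-1-yl)oxy]methyl}benzene | C[C@@H](COCc1ccccc1)C#C | intermediate
5 | 3-ethoxycyclohex-2-en-1-one | CCOC1=CC(=O)CCC1 | starting material
6 | 1-[(3R)-4-(benzyloxy)-3-methylbut-1-yn-1-yl]-3-ethoxycyclohex-2-en-1-ol (carbinol epimers) | C[C@@H](COCc1ccccc1)C#CC1(O)C=C(OCC)CCC1 | intermediate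
7 | 3-[(3R)-4-(benzyloxy)-3-methylbut-1-yn-1-yl]cyclohex-2-en-1-one | C[C@@H](COCc1ccccc1)C#CC1=CC(=O)CCC1 | intermediate
8 | (3S)-3-[(3R)-4-(benzyloxy)-3-methylbut-1-yn-1-yl]-3-methylcyclohexan-1-one | C[C@@H](COCc1ccccc1)C#C[C@@]1(C)CCCC(=O)C1 | intermediate
9 | ({(2R)-2-methyl-4-[(1S)-1,3,3-trimethylcyclohexyl]but-3-yn-1-yl}oxymethyl)benzene | C[C@@H](COCc1ccccc1)C#C[C@@]1(C)CCCC(C)(C)C1 | intermediate
10 | ethyl 2-cyclopropylideneacetate | CCOC(=O)C=C1CC1 | starting material
11 | 2-cyclopropylideneethan-1-ol | OCC=C1CC1 | intermediate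
12 | [(2R)-1-oxaspiro[2.2]pentan-2-yl]methanol | OC[C@H]1OC12CC2 | intermediate
13 | (2S)-2-(hydroxymethyl)cyclobutan-1-one | C1C[C@@H](CO)C1=O | intermediate
14 | (2S)-2-{[(tert-butyldimethylsilyl)oxy]methyl}cyclobutan-1-one | C1C[C@@H](CO[Si](C)(C)C(C)(C)C)C1=O | intermediate
15 | (6S)-2-[(2R)-1-(benzyloxy)propan-2-yl]-6-{[(tert-butyldimethylsilyl)oxy]methyl}-3-[(1S)-1,3,3-trimethylcyclohexyl]cyclohex-2-en-1-one | C[C@@H](COCc1ccccc1)C1=C([C@@]2(C)CCCC(C)(C)C2)CC[C@@H](CO[Si](C)(C)C(C)(C)C)C1=O | intermediate
16 | (6S)-6-{[(tert-butyldimethylsilyl)oxy]methyl}-2-[(2R)-1-hydroxypropan-2-yl]-3-[(1S)-1,3,3-trimethylcyclohexyl]cyclohex-2-en-1-one | C[C@@H](CO)C1=C([C@@]2(C)CCCC(C)(C)C2)CC[C@@H](CO[Si](C)(C)C(C)(C)C)C1=O | intermediate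
17 | (2R)-2-{(5S)-5-{[(tert-butyldimethylsilyl)oxy]methyl}-6-oxo-2-[(1S)-1,3,3-trimethylcyclohexyl]cyclohex-1-en-1-yl}propanal | C[C@@H](C=O)C1=C([C@@]2(C)CCCC(C)(C)C2)CC[C@@H](CO[Si](C)(C)C(C)(C)C)C1=O | intermediate
18 | (2R)-2-{(5S)-5-{[(tert-butyldimethylsilyl)oxy]methyl}-6-oxo-2-[(1S)-1,3,3-trimethylcyclohexyl]cyclohex-1-en-1-yl}propanoic acid | C[C@@H](C(=O)O)C1=C([C@@]2(C)CCCC(C)(C)C2)CC[C@@H](CO[Si](C)(C)C(C)(C)C)C1=O | intermediate
19 | (2R)-2-{(5S)-5-(hydroxymethyl)-6-oxo-2-[(1S)-1,3,3-trimethylcyclohexyl]cyclohex-1-en-1-yl}propanoic acid | C[C@@H](C(=O)O)C1=C([C@@]2(C)CCCC(C)(C)C2)CC[C@@H](CO)C1=O | intermediate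
20 | (2R)-2-{(5S)-5-[(formyloxy)methyl]-6-oxo-2-[(1S)-1,3,3-trimethylcyclohexyl]cyclohex-1-en-1-yl}propanoic acid | C[C@@H](C(=O)O)C1=C([C@@]2(C)CCCC(C)(C)C2)CC[C@@H](COC=O)C1=O | target

Total step count: 12. Longest linear sequence: 9 steps (steps 1–5 and 9–12).

**Steps most likely to fail**

Step 9.
- What may go wrong: oxidative coupling of the doubly branched alkyne with the ketone may be too slow. β-Hydride elimination at C5 may open the seven-membered nickelacycle. Cleavage on the substituted side, or reversed alkyne orientation, may erode the selectivity.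
- Fallback: it sets out from 9 and 14, comes back at 15, and splits the same four-to-six enlargement into stoichiometric stages.
- First stage: alkyne 9 is converted with Ti(OiPr)4 and two equivalents of iPrMgCl (Et2O, −78 to −30 °C) into the titanacyclopropene F1. This adds to cyclobutanone 14 through its less hindered carbon.
- Second stage: I2 cleaves the remaining vinyl–titanium bond to give the (Z)-iodoalkenyl cyclobutanol F2.
- Third stage: Pd(OAc)2/PCy3 and Cs2CO3 in toluene at 80 °C bring about oxidative addition to zerovalent palladium, alkoxide binding, β-carbon elimination of the unsubstituted cyclobutane bond and reductive elimination to 15.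

Step 4.
- What may go wrong: competing 1,6-addition at the alkyne terminus, 1,2-addition of the Grignard reagent, or poor facial selectivity with the small methyl nucleophile.
- Fallback: it sets out from 4, comes back at 8, and makes the bond to the quaternary carbon from the alkyne side.
- Procedure: alkyne 4 is lithiated (n-BuLi) and transmetallated with Me2AlCl to the dimethylaluminium acetylide F3. This is added 1,4 to purchased 3-methylcyclohex-2-en-1-one F4 under Ni(acac)2/iBu2AlH catalysis (Et2O, 0 °C).
- Stereochemistry: no facial control is expected. Because 4 is a single enantiomer the products are diastereomers, and 8 is separated from its C3 epimer F5 by preparative HPLC.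

Step 5.
- What may go wrong: proton loss or hydride shift of the tertiary cation instead of methyl capture, or attack of the Lewis acid on the benzyl ether.
- Fallback: it sets out from 8, comes back at 9, and replaces the cation by a radical.
- First stage: Wittig methylenation (Ph3P=CH2, THF) gives the exocyclic alkene F6.
- Second stage: hydrogen-atom-transfer hydromethylation (Fe(acac)3, PhSiH3) uses formaldehyde octylsulfonylhydrazone F7, made in the flask from octane-1-sulfonyl hydrazide and formaldehyde. It gives the alkyl sulfonyl hydrazide F8.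
- Third stage: warming F8 in MeOH at 60 °C expels sulfinate and nitrogen and leaves the second methyl group of 9.

**Further compounds**
F1 | step 9 | diisopropoxytitanacyclopropene of alkyne 9 | C[C@@H](COCc1ccccc1)C1=C([C@@]2(C)CCCC(C)(C)C2)[Ti]1(OC(C)C)OC(C)C
F2 | step 9 | (2S)-1-{(Z)-(3R)-4-(benzyloxy)-1-iodo-3-methyl-1-[(1S)-1,3,3-trimethylcyclohexyl]but-1-en-2-yl}-2-{[(tert-butyldimethylsilyl)oxy]methyl}cyclobutan-1-ol (carbinol configuration open) | I/C([C@@]2(C)CCCC(C)(C)C2)=C(/[C@@H](C)COCc1ccccc1)C3(O)CC[C@H]3CO[Si](C)(C)C(C)(C)C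
F3 | step 4 | [(3R)-4-(benzyloxy)-3-methylbut-1-yn-1-yl]dimethylaluminium | C[C@@H](COCc1ccccc1)C#C[Al](C)C
F4 | step 4 | 3-methylcyclohex-2-en-1-one (purchased) | CC1=CC(=O)CCC1
F5 | step 4 | (3R)-3-[(3R)-4-(benzyloxy)-3-methylbut-1-yn-1-yl]-3-methylcyclohexan-1-one | C[C@@H](COCc1ccccc1)C#C[C@]1(C)CCCC(=O)C1
F6 | step 5 | ({(2R)-2-methyl-4-[(1S)-1-methyl-3-methylidenecyclohexyl]but-3-yn-1-yl}oxymethyl)benzene | C[C@@H](COCc1ccccc1)C#C[C@@]1(C)CCCC(=C)C1
F7 | step 5 | N'-methylideneoctane-1-sulfonohydrazide | C=NNS(=O)(=O)CCCCCCCC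
F8 | step 5 | N'-({(3S)-3-[(3R)-4-(benzyloxy)-3-methylbut-1-yn-1-yl]-1,3-dimethylcyclohexyl}methyl)octane-1-sulfonohydrazide | C[C@@H](COCc1ccccc1)C#C[C@@]1(C)CCCC(C)(CNNS(=O)(=O)CCCCCCCC)C1
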